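The route rests on disconnecting the O1–C2 bond of the dihydrobenzofuran. In the last step, global phenol unmasking and dilute acid turn the benzylic carbinol that sits para to the 4-OH of the guaiacyl ring into a p-quinone methide; the ring-B phenol oxygen (O1), ortho to the C3a–C3 bond, adds to the methide carbon (C2), closing the furan ring trans to the C3 hydroxymethyl group and delivering the natural product directly, as in 8–5′ neolignan biosynthesis. The precursor is an open-chain 1,2-diarylpropane-1,3-diol already carrying the side-chain sulfate; its single controlling stereocentre (future C3) comes from an Evans aldol reaction.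

Key step: step 8

Remark: TBS = tert-butyldimethylsilyl; sulfated intermediates are drawn and handled as sodium salts, and the target is delivered as the free hydrogen sulfate after cation exchange; locants O1, C2, C3, C3a follow the benzofuran numbering of the target.

Step 1
Reactants: 1 dihydroconiferyl alcohol
Product: 2 2-bromo-4-(3-hydroxypropyl)-6-methoxyphenol
Conditions: NBS (1.0 equiv), iPr2NH (10 mol %), CH2Cl2, 0 °C → rt
Reagents that add atoms: N-bromosuccinimide, O=C1CCC(=O)N1Br
Why: Electrophilic aromatic bromination in which the free phenol OH is the dominant director, its para position being blocked by the propyl chain and one ortho position by OMe, so the remaining ortho carbon should be brominated; no stereocentre is formed.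

Step 2
Reactants: 2 2-bromo-4-(3-hydroxypropyl)-6-methoxyphenol
Product: 3 1-bromo-2-(TBS-oxy)-5-[3-(TBS-oxy)propyl]-3-methoxybenzene
Conditions: TBSCl (2.5 equiv), imidazole (5 equiv), DMF, rt
Reagents that add atoms: tert-butyldimethylsilyl chloride, CC(C)(C)[Si](C)(C)Cl
Why: Imidazole-promoted silylation (Corey protocol) should cap phenol and primary alcohol in one operation, giving an aryl silyl ether (acid-stable, fluoride-labile) and a primary alkyl silyl ether (acid-labile) that can be told apart later.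

Step 3
Reactants: 3 1-bromo-2-(TBS-oxy)-5-[3-(TBS-oxy)propyl]-3-methoxybenzene; 4 (S)-3-acetyl-4-benzyloxazolidin-2-one
Product: 7 (S)-4-benzyl-3-{2-[2-(TBS-oxy)-3-methoxy-5-(3-(TBS-oxy)propyl)phenyl]acetyl}oxazolidin-2-one, via lithium enolate 5 (not isolated), via chlorozinc enolate 6 (not isolated)
Conditions: 4, LiHMDS, THF, −78 °C; ZnCl2, −78 °C → rt; then 3, Pd(dba)2 (3 mol %), Q-Phos (3 mol %), THF, rt → 50 °C
Reagents that add atoms: none
Why: Pd-catalysed α-arylation of a zinc enolate (Reformatsky–Negishi-type coupling), in which the weakly basic zinc enolate transmetalates to the arylpalladium bromide and reductive elimination forms the aryl–CH2 bond without harming the silyl ethers or the auxiliary stereocentre; no new stereocentre is formed.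

Step 4
Reactants: 7 (S)-4-benzyl-3-{2-[2-(TBS-oxy)-3-methoxy-5-(3-(TBS-oxy)propyl)phenyl]acetyl}oxazolidin-2-one; 8 4-(TBS-oxy)-3-methoxybenzaldehyde
Product: 10 (S)-4-benzyl-3-{(2S,3S)-3-hydroxy-3-[4-(TBS-oxy)-3-methoxyphenyl]-2-[2-(TBS-oxy)-3-methoxy-5-(3-(TBS-oxy)propyl)phenyl]propanoyl}oxazolidin-2-one, via Z-boron enolate 9 (not isolated)
Conditions: Bu2BOTf, iPr2NEt, CH2Cl2, −78 → 0 °C; 8, −78 → 0 °C; then pH 7 buffer, MeOH, 30% H2O2, 0 °C; chromatography
Reagents that add atoms: none
Why: Evans syn-aldol reaction through the (Z)-boron enolate and a Zimmerman–Traxler chair, in which the benzyl group of the (S)-auxiliary shields one enolate face so that the α-carbon (future C3) should form as 2S, while the 3S carbinol centre is of no consequence because it is planarised in step 8.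

Step 5
Reactants: 10 Evans syn-aldol adduct
Product: 11 (S)-4-benzyl-3-{(2S,3S)-3-hydroxy-2-[5-(3-hydroxypropyl)-3-methoxy-2-(TBS-oxy)phenyl]-3-[4-(TBS-oxy)-3-methoxyphenyl]propanoyl}oxazolidin-2-one
Conditions: AcOH/THF/H2O (3:1:1), rt
Reagents that add atoms: none
Why: Acid-catalysed silyl ether hydrolysis is much faster for the unhindered primary alkyl TBS ether than for aryl TBS ethers, so only the side-chain alcohol should be freed and both stereocentres remain untouched.

Step 6
Reactants: 11 side-chain alcohol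
Product: 12 sodium 3-{3-[(2S,3S)-1-((S)-4-benzyl-2-oxooxazolidin-3-yl)-3-hydroxy-1-oxo-3-(4-(TBS-oxy)-3-methoxyphenyl)propan-2-yl]-5-methoxy-4-(TBS-oxy)phenyl}propyl sulfate
Conditions: SO3·pyridine (1.3 equiv), pyridine, 0 °C → rt; aq NaHCO3
Reagents that add atoms: sulfur trioxide–pyridine complex, O=S(=O)([O-])[n+]1ccccc1; sodium hydrogen carbonate, [Na+].OC([O-])=O
Why: O-Sulfation with an SO3–amine complex, in which the unhindered primary alcohol should react far faster than the hindered, hydrogen-bonded secondary benzylic carbinol, while the oxygen of the future CH2OH does not yet exist (it is masked as the imide).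

Step 7
Reactants: 12 imide sulfate sodium salt
Product: 13 sodium 3-{3-[(1S,2R)-1,3-dihydroxy-1-(4-(TBS-oxy)-3-methoxyphenyl)propan-2-yl]-5-methoxy-4-(TBS-oxy)phenyl}propyl sulfate
Conditions: LiBH4, MeOH (1.5 equiv), THF, 0 °C
Reagents that add atoms: none
Why: Reductive cleavage of the N-acyl oxazolidinone by LiBH4 (standard auxiliary removal) should give the primary alcohol without enolisation, so the aryl-bearing centre keeps its configuration (now R by CIP), and sulfate monoester anions and aryl silyl ethers are inert to borohydride.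

Step 8
Reactants: 13 bis-silylated diol sulfate sodium salt
Product: 16 3-[(2S,3R)-2-(4-hydroxy-3-methoxyphenyl)-3-(hydroxymethyl)-7-methoxy-2,3-dihydro-1-benzofuran-5-yl]propyl hydrogen sulfate, via bisphenol diol 14 (not isolated), via p-quinone methide 15 (not isolated)
Conditions: TBAF (2.2 equiv), THF, 0 °C; then 1 M aq HCl to pH 1–2, THF/H2O, rt; Dowex 50W (H+), C18
Reagents that add atoms: none
Why: Fluoride frees both phenols (14); in dilute aqueous acid the benzylic hydroxyl at the future C2, para to the ring-A 4-OH, is protonated and lost as water to give p-quinone methide 15, and the ring-B phenol oxygen, held ortho to the future C3, adds to the methide carbon in a 1,6 (oxa-Michael) sense with rearomatisation of ring A. The closest known reaction type is the acid-promoted dehydrative cyclisation of o-hydroxyaryl-substituted p-hydroxybenzyl alcohols through p-quinone methides, the step that forms the phenylcoumaran ring in 8–5′ lignan biosynthesis. The furan ring closes in a 5-exo-trig mode, the exocyclic C=C of the methide being attacked at the carbon that becomes C2. The new C2 stereocentre is set by substrate control from C3: attack anti to the CH2OH group gives the trans ring, which should also be the thermodynamic product because closure is reversible under these conditions, so either configuration of the carbinol converges on (2S,3R). The step needs O1 to win over other nucleophiles and C3 to keep its configuration; the five-membered closure should outrun water (reversible), the primary alcohol (4-exo) and C3–H loss to the stilbene, and the alkyl sulfate monoester is inert to dilute aqueous acid at room temperature.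

Compound list
1 | dihydroconiferyl alcohol, 4-(3-hydroxypropyl)-2-methoxyphenol | COc1cc(CCCO)ccc1O | starting material
2 | 2-bromo-4-(3-hydroxypropyl)-6-methoxyphenol | COc1cc(CCCO)cc(Br)c1O | intermediate
3 | 1-bromo-2-(TBS-oxy)-5-[3-(TBS-oxy)propyl]-3-methoxybenzene | COc1cc(CCCO[Si](C)(C)C(C)(C)C)cc(Br)c1O[Si](C)(C)C(C)(C)C | intermediate
4 | (S)-3-acetyl-4-benzyloxazolidin-2-one | CC(=O)N1C(=O)OC[C@@H]1Cc1ccccc1 | starting material
5 | lithium enolate of 4 | [Li]OC(=C)N1C(=O)OC[C@@H]1Cc1ccccc1 | intermediate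
6 | chlorozinc enolate of 4 (drawn C-bound) | Cl[Zn]CC(=O)N1C(=O)OC[C@@H]1Cc1ccccc1 | intermediate
7 | (S)-4-benzyl-3-{2-[2-(TBS-oxy)-3-methoxy-5-(3-(TBS-oxy)propyl)phenyl]acetyl}oxazolidin-2-one | COc1cc(CCCO[Si](C)(C)C(C)(C)C)cc(CC(=O)N2C(=O)OC[C@@H]2Cc2ccccc2)c1O[Si](C)(C)C(C)(C)C | intermediate
8 | 4-(TBS-oxy)-3-methoxybenzaldehyde (O-TBS-vanillin) | COc1cc(C=O)ccc1O[Si](C)(C)C(C)(C)C | starting material
9 | (Z)-dibutylboron enolate of 7 | CCCCB(CCCC)O/C(=C\c1cc(CCCO[Si](C)(C)C(C)(C)C)cc(OC)c1O[Si](C)(C)C(C)(C)C)N1C(=O)OC[C@@H]1Cc1ccccc1 | intermediate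
10 | Evans syn-aldol adduct, (4S)-auxiliary, (2S,3S)-acyl chain, three TBS ethers | O=C(N1C(=O)OC[C@@H]1Cc1ccccc1)[C@@H](c1cc(CCCO[Si](C)(C)C(C)(C)C)cc(OC)c1O[Si](C)(C)C(C)(C)C)[C@H](O)c1ccc(O[Si](C)(C)C(C)(C)C)c(OC)c1 | intermediate
11 | aldol adduct with free 3-hydroxypropyl chain, two aryl TBS ethers | O=C(N1C(=O)OC[C@@H]1Cc1ccccc1)[C@@H](c1cc(CCCO)cc(OC)c1O[Si](C)(C)C(C)(C)C)[C@H](O)c1ccc(O[Si](C)(C)C(C)(C)C)c(OC)c1 | intermediate
12 | sodium propyl sulfate of 11 | O=C(N1C(=O)OC[C@@H]1Cc1ccccc1)[C@@H](c1cc(CCCOS(=O)(=O)[O-])cc(OC)c1O[Si](C)(C)C(C)(C)C)[C@H](O)c1ccc(O[Si](C)(C)C(C)(C)C)c(OC)c1.[Na+] | intermediate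
13 | sodium 3-{3-[(1S,2R)-1,3-dihydroxy-1-(4-(TBS-oxy)-3-methoxyphenyl)propan-2-yl]-5-methoxy-4-(TBS-oxy)phenyl}propyl sulfate | OC[C@@H](c1cc(CCCOS(=O)(=O)[O-])cc(OC)c1O[Si](C)(C)C(C)(C)C)[C@H](O)c1ccc(O[Si](C)(C)C(C)(C)C)c(OC)c1.[Na+] | intermediate
14 | sodium 3-{3-[(1S,2R)-1,3-dihydroxy-1-(4-hydroxy-3-methoxyphenyl)propan-2-yl]-4-hydroxy-5-methoxyphenyl}propyl sulfate | OC[C@@H](c1cc(CCCOS(=O)(=O)[O-])cc(OC)c1O)[C@H](O)c1ccc(O)c(OC)c1.[Na+] | intermediate
15 | 3-{4-hydroxy-3-[(2R)-1-hydroxy-3-(3-methoxy-4-oxocyclohexa-2,5-dien-1-ylidene)propan-2-yl]-5-methoxyphenyl}propyl hydrogen sulfate (p-quinone methide) | OC[C@@H](c1cc(CCCOS(=O)(=O)O)cc(OC)c1O)C=C1C=CC(=O)C(OC)=C1 | intermediate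
16 | 3-[(2S,3R)-2-(4-hydroxy-3-methoxyphenyl)-3-(hydroxymethyl)-7-methoxy-2,3-dihydro-1-benzofuran-5-yl]propyl hydrogen sulfate | COc1cc([C@H]2Oc3c(OC)cc(CCCOS(=O)(=O)O)cc3[C@@H]2CO)ccc1O | target

Total step count: 8. Longest linear sequence: 8 steps (1 → 2 → 3 → 7 → 10 → 11 → 12 → 13 → 16); 4 and 8 are purchased.

Steps most likely to fail

Step 3. The imide-derived zinc enolate may decompose (ketene loss, self-acylation) faster than it transmetalates to the hindered arylpalladium species. Fallback: setting out from 3, the same bromide is coupled (Pd(dba)2, Q-Phos, THF, rt) with the commercial, stable Reformatsky reagent (2-tert-butoxy-2-oxoethyl)zinc bromide to give the tert-butyl arylacetate F1. The tert-butyl ester is cleaved with TMSOTf/2,6-lutidine, which spares the silyl ethers, to give the arylacetic acid F2. This is activated as the mixed pivalic anhydride F3 (PivCl, Et3N, THF, −20 °C, not isolated) and used to N-acylate lithiated (S)-4-benzyloxazolidin-2-one (n-BuLi, −78 °C), coming back to the route at 7.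

Step 6. Sulfation may not discriminate cleanly: the secondary benzylic hydroxyl may also be sulfated and then ionise or eliminate. Fallback: setting out from 10, the carbinol is first blocked (TBSOTf, 2,6-lutidine, CH2Cl2, −78 °C) as the benzylic silyl ether F4. Selective acidic cleavage of the primary silyl ether (AcOH/THF/H2O) gives the alcohol F5, now the only free hydroxyl. It is sulfated (SO3·pyridine; NaHCO3) to the sodium sulfate F6 and reduced (LiBH4) to the primary alcohol F7. TBAF then frees the two phenols to give the bisphenol benzylic silyl ether F8 (not isolated), and dilute aqueous acid ionises the p-hydroxybenzylic silyl ether directly to the quinone methide, so the route is rejoined at 15.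

Step 8. The C3 configuration may erode if the quinone methide tautomerises to the stilbene and is re-protonated, trans selectivity may be incomplete, or the sulfate may be lost by acid solvolysis. Fallback: setting out from 13, both hydroxyls are acetylated (Ac2O, pyridine, DMAP) to give the diacetate F9. TBAF in THF at 0 °C then generates the quinone methide acetate F10 (not isolated) without acid, by 1,6-elimination of the benzylic acetate from the ring-A phenoxide, and the ring-B phenoxide closes the ring to the cyclised acetate F11. Methanolysis (K2CO3, MeOH) and cation exchange return to the route at 16.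

Further compounds
F1 | step 3 | tert-butyl 2-[2-(TBS-oxy)-3-methoxy-5-(3-(TBS-oxy)propyl)phenyl]acetate | COc1cc(CCCO[Si](C)(C)C(C)(C)C)cc(CC(=O)OC(C)(C)C)c1O[Si](C)(C)C(C)(C)C
F2 | step 3 | 2-[2-(TBS-oxy)-3-methoxy-5-(3-(TBS-oxy)propyl)phenyl]acetic acid | COc1cc(CCCO[Si](C)(C)C(C)(C)C)cc(CC(=O)O)c1O[Si](C)(C)C(C)(C)C
F3 | step 3 | mixed pivalic anhydride of F2 | COc1cc(CCCO[Si](C)(C)C(C)(C)C)cc(CC(=O)OC(=O)C(C)(C)C)c1O[Si](C)(C)C(C)(C)C
F4 | step 6 | benzylic O-TBS ether of 10 | O=C(N1C(=O)OC[C@@H]1Cc1ccccc1)[C@@H](c1cc(CCCO[Si](C)(C)C(C)(C)C)cc(OC)c1O[Si](C)(C)C(C)(C)C)[C@H](O[Si](C)(C)C(C)(C)C)c1ccc(O[Si](C)(C)C(C)(C)C)c(OC)c1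
F5 | step 6 | benzylic O-TBS ether of 11 (free 3-hydroxypropyl chain) | O=C(N1C(=O)OC[C@@H]1Cc1ccccc1)[C@@H](c1cc(CCCO)cc(OC)c1O[Si](C)(C)C(C)(C)C)[C@H](O[Si](C)(C)C(C)(C)C)c1ccc(O[Si](C)(C)C(C)(C)C)c(OC)c1
F6 | step 6 | benzylic O-TBS ether of 12 (sodium sulfate) | O=C(N1C(=O)OC[C@@H]1Cc1ccccc1)[C@@H](c1cc(CCCOS(=O)(=O)[O-])cc(OC)c1O[Si](C)(C)C(C)(C)C)[C@H](O[Si](C)(C)C(C)(C)C)c1ccc(O[Si](C)(C)C(C)(C)C)c(OC)c1.[Na+]
F7 | step 6 | benzylic O-TBS ether of 13 (primary alcohol, sodium sulfate) | OC[C@@H](c1cc(CCCOS(=O)(=O)[O-])cc(OC)c1O[Si](C)(C)C(C)(C)C)[C@H](O[Si](C)(C)C(C)(C)C)c1ccc(O[Si](C)(C)C(C)(C)C)c(OC)c1.[Na+]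
F8 | step 6 | benzylic O-TBS ether of 14 (both phenols free) | OC[C@@H](c1cc(CCCOS(=O)(=O)[O-])cc(OC)c1O)[C@H](O[Si](C)(C)C(C)(C)C)c1ccc(O)c(OC)c1.[Na+]
F9 | step 8 | diacetate of 13 | CC(=O)OC[C@@H](c1cc(CCCOS(=O)(=O)[O-])cc(OC)c1O[Si](C)(C)C(C)(C)C)[C@H](OC(C)=O)c1ccc(O[Si](C)(C)C(C)(C)C)c(OC)c1.[Na+]
F10 | step 8 | p-quinone methide carrying the primary acetate (sodium sulfate) | CC(=O)OC[C@@H](c1cc(CCCOS(=O)(=O)[O-])cc(OC)c1O)C=C1C=CC(=O)C(OC)=C1.[Na+]
F11 | step 8 | 3-O-acetate of 16 as sodium sulfate | COc1cc([C@H]2Oc3c(OC)cc(CCCOS(=O)(=O)[O-])cc3[C@@H]2COC(C)=O)ccc1O.[Na+]
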